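**Retrosynthetic overview**

- The target is opened by a reductive radical cascade (7-exo, then 5-exo) to a bicyclo[3.3.1]nonane-2,4,9-trione carrying Cl and prenyl at C-3 and an endo prenyl at C-7; the seven-membered ring and then the cyclopentane are formed last.
- The bicycle is opened at C-1–C-8 (cationic ring closure) to a dearomatised 6-geranyl-6-lavandulyl chloro-trione; this closes the bridged cyclohexanone.
- Key step: face-selective dearomative C-geranylation of a fully substituted chloro(lavandulyl)acylphloroglucinol, which breaks the aromatic ring and sets the C-5 quaternary centre against the pre-set C-7 centre; a C-prenylation then makes C-3 quaternary.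
- The arene comes from phloroglucinol by Friedel–Crafts acylation, monochlorination (blocking group and later radical handle) and C-alkylation with (S)-lavandulyl iodide from resolved lavandulol.
- Ring order: phloroglucinol ring, bridged cyclohexanone, seven-membered ring, cyclopentane.

Assumption: lavandulol is bought as the racemate; C-1 to C-9 for the bicyclic compounds are the usual bicyclo[3.3.1]nonane locants (C-1 acyl bridgehead, C-5 geranyl bridgehead, C-9 bridging carbonyl).

**Route**

Step 1
Reactants: 1 (±)-lavandulol
Product: 2 (S)-lavandulol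
Conditions: Candida antarctica lipase B (immobilised), vinyl acetate (0.7 equiv), hexane, 25 °C, to about 65% conversion
Reagents that add atoms: none
Why: Lipase-catalysed kinetic resolution by enantioselective transesterification, in which the (R)-alcohol is acetylated faster so that the recovered alcohol is (S)-2 of high ee, carrying the future C-7 stereocentre.

Step 2
Reactants: 2 (S)-lavandulol
Product: 3 (S)-lavandulyl iodide
Conditions: I2, PPh3, imidazole, CH2Cl2, 0 °C
Reagents that add atoms: iodine, II
Why: Appel-type iodination (Garegg–Samuelsson conditions), an SN2 displacement at the primary carbon that leaves the adjacent stereocentre untouched.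

Step 3
Reactants: 4 phloroglucinol; 5 isobutyryl chloride
Product: 6 phlorisobutyrophenone
Conditions: AlCl3 (3.5 equiv), PhNO2, 65 °C; aq HCl
Reagents that add atoms: none
Why: Friedel–Crafts acylation of the electron-rich triol stops after one acylation because the chelated aryl ketone deactivates the ring.

Step 4
Reactants: 6 phlorisobutyrophenone
Product: 7 3-chlorophlorisobutyrophenone
Conditions: SO2Cl2 (1.0 equiv), Et2O, 0 °C
Reagents that add atoms: sulfuryl chloride, ClS(Cl)(=O)=O
Why: Electrophilic aromatic chlorination, where the two free ring positions of 6 are equivalent so one equivalent gives a single monochloride whose chlorine blocks that carbon now and is the radical leaving group later.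

Step 5
Reactants: 7 3-chlorophlorisobutyrophenone; 3 (S)-lavandulyl iodide
Product: 8 3-chloro-5-[(R)-lavandulyl]phlorisobutyrophenone
Conditions: NaH (2.2 equiv), toluene, 80 °C
Reagents that add atoms: none
Why: Phenolate C-alkylation (SN2) in a non-polar medium takes place at the only unsubstituted ring carbon, and the side-chain stereocentre is not involved (its descriptor changes to R only through the priority change).

Step 6
Reactants: 8 3-chloro-5-[(R)-lavandulyl]phlorisobutyrophenone; 9 geranyl bromide
Product: 10 (6R)-4-chloro-6-geranyl-3,5-dihydroxy-2-isobutyryl-6-[(R)-lavandulyl]cyclohexa-2,4-dien-1-one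
Conditions: CsOH·H2O (3 equiv), N-(9-anthracenylmethyl)-O-allylcinchonidinium bromide (10 mol%), toluene–CH2Cl2, −50 °C
Reagents that add atoms: none
Why: Proposed new method: the planar phloroglucinate is expected to ion-pair with the chiral ammonium cation so that one face is shielded and the allylic bromide alkylates by SN2 at the alkyl-bearing ring carbon (the acyl- and chloro-bearing carbons are deactivated) from the open face, which breaks aromaticity and sets the quaternary C-6 centre by catalyst control whatever the remote side-chain centre, the closest known reaction being the cinchona phase-transfer-catalysed enantioselective alkylative dearomatisation of acylphloroglucinols.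

Step 7
Reactants: 10 (6R)-4-chloro-6-geranyl-3,5-dihydroxy-2-isobutyryl-6-[(R)-lavandulyl]cyclohexa-2,4-dien-1-one; 11 prenyl bromide
Product: 12 (6S)-4-chloro-6-geranyl-3-hydroxy-2-isobutyryl-6-[(R)-lavandulyl]-4-prenylcyclohex-2-ene-1,5-dione (C-4 epimers)
Conditions: NaOMe (2.1 equiv), MeOH, 0 °C, then 11 (1.1 equiv), 0 to 25 °C; aq HCl
Reagents that add atoms: none
Why: C-Alkylation of the vinylogous-acid dianion (the lupulone-type allylation) occurs at the more basic chloro-substituted carbon in a protic solvent and makes C-4 quaternary as an inconsequential epimer mixture, because this centre later becomes a planar radical.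

Step 8
Reactants: 12 (6S)-4-chloro-6-geranyl-3-hydroxy-2-isobutyryl-6-[(R)-lavandulyl]-4-prenylcyclohex-2-ene-1,5-dione
Product: 14 (1S,5S,7R)-3-chloro-5-geranyl-1-isobutyryl-8,8-dimethyl-3,7-diprenylbicyclo[3.3.1]nonane-2,4,9-trione (7-prenyl endo; C-3 epimers), via tertiary side-chain carbocation 13 (not isolated)
Conditions: HCO2H (neat), 25 °C, 12 h
Reagents that add atoms: none
Why: Biomimetic cationic cyclisation (C-alkylation of a beta-triketone enol by a tertiary carbocation), in which C-4 of 12 is quaternary so the acyl-bearing carbon is the only carbon nucleophile, O-alkylation is reversible in formic acid, the new C-1 centre is fixed by the face on which the side chain sits at C-6, and the C-6/side-chain relationship from step 6 allows C–C closure only through the boat-like transition state that leaves the prenylmethyl group on the C-3 side (7-endo).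

Step 9
Reactants: 14 (1S,5S,7R)-3-chloro-5-geranyl-1-isobutyryl-8,8-dimethyl-3,7-diprenylbicyclo[3.3.1]nonane-2,4,9-trione
Product: 18 target CNP0379246.1, via C-3 radical 15 (not isolated), via tertiary alkyl radical 16 (not isolated), via isopropyl radical 17 (not isolated)
Conditions: Bu3SnH (1.3 equiv, syringe pump over 6 h), 2,2'-azobis(isobutyronitrile) (0.2 equiv), benzene (0.005 M), 80 °C
Reagents that add atoms: none
Why: Tin hydride radical cascade in which chlorine abstraction gives planar radical 15, which adds 7-exo to the endo prenyl group from the only face it can reach (setting C-3 and, with the bulky radical terminus pseudo-equatorial on the C-1 side of the twisted two-carbon bridge, the ring-fusion CH), radical 16 then closes 5-exo through a Beckwith chair onto the C-3 prenyl group so that the new radical carbon is trans to the bridge CH2, and radical 17 takes hydrogen from Bu3SnH to give the isopropyl group.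

**Compound list**

1 | (±)-lavandulol | OCC(C(C)=C)CC=C(C)C | starting material
2 | (S)-lavandulol | OC[C@H](C(C)=C)CC=C(C)C | intermediate
3 | (S)-lavandulyl iodide | IC[C@H](C(C)=C)CC=C(C)C | intermediate
4 | phloroglucinol | Oc1cc(O)cc(O)c1 | starting material
5 | isobutyryl chloride | CC(C)C(Cl)=O | starting material
6 | phlorisobutyrophenone (2-methyl-1-(2,4,6-trihydroxyphenyl)propan-1-one) | CC(C)C(=O)c1c(O)cc(O)cc1O | intermediate
7 | 3-chlorophlorisobutyrophenone | CC(C)C(=O)c1c(O)cc(O)c(Cl)c1O | intermediate
8 | 3-chloro-5-[(R)-lavandulyl]phlorisobutyrophenone | CC(C)C(=O)c1c(O)c(Cl)c(O)c(C[C@H](C(C)=C)CC=C(C)C)c1O | intermediate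
9 | geranyl bromide (E) | BrC/C=C(\C)CCC=C(C)C | starting material
10 | (6R)-4-chloro-6-geranyl-3,5-dihydroxy-2-isobutyryl-6-[(R)-lavandulyl]cyclohexa-2,4-dien-1-one | CC(C)C(=O)C1=C(O)C(Cl)=C(O)[C@@](C/C=C(\C)CCC=C(C)C)(C[C@H](C(C)=C)CC=C(C)C)C1=O | intermediate
11 | prenyl bromide | BrCC=C(C)C | starting material
12 | (6S)-4-chloro-6-geranyl-3-hydroxy-2-isobutyryl-6-[(R)-lavandulyl]-4-prenylcyclohex-2-ene-1,5-dione (C-4 epimers) | CC(C)C(=O)C1=C(O)C(Cl)(CC=C(C)C)C(=O)[C@@](C/C=C(\C)CCC=C(C)C)(C[C@H](C(C)=C)CC=C(C)C)C1=O | intermediate
13 | tertiary side-chain carbocation from 12 | CC(C)C(=O)C1=C(O)C(Cl)(CC=C(C)C)C(=O)[C@@](C/C=C(\C)CCC=C(C)C)(C[C@H]([C+](C)C)CC=C(C)C)C1=O | intermediate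
14 | (1S,5S,7R)-3-chloro-5-geranyl-1-isobutyryl-8,8-dimethyl-3,7-diprenylbicyclo[3.3.1]nonane-2,4,9-trione (7-prenyl endo; C-3 epimers) | CC(C)=CCC/C(C)=C/C[C@]12C[C@@H](CC=C(C)C)C(C)(C)[C@](C(=O)C(C)C)(C1=O)C(=O)C(Cl)(CC=C(C)C)C2=O | intermediate
15 | C-3 radical from 14 | CC(C)=CCC/C(C)=C/C[C@]12C[C@@H](CC=C(C)C)C(C)(C)[C@](C(=O)C(C)C)(C1=O)C(=O)[C](CC=C(C)C)C2=O | intermediate
16 | tertiary alkyl radical after the 7-exo closure | CC(C)=CCC/C(C)=C/C[C@@]12C[C@H]3C[C@H]([C](C)C)[C@@](CC=C(C)C)(C1=O)C(=O)[C@@](C(=O)C(C)C)(C2=O)C3(C)C | intermediate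
17 | isopropyl radical after the 5-exo closure | CC(C)=CCC/C(C)=C/C[C@@]12C[C@H]3C[C@@H]4C(C)(C)[C@@H]([C](C)C)C[C@]4(C1=O)C(=O)[C@@](C(=O)C(C)C)(C2=O)C3(C)C | intermediate
18 | target CNP0379246.1: 1S,3S,5R,7R bicyclic core; C-3 and C-7 joined by a CH2–CH bridge; cyclopentane fused on the C-3–CH bond with R ring-fusion CH (gem-dimethyl carbon syn to C-2) and R CH-isopropyl (trans to the bridge CH2) | CC(C)=CCC/C(C)=C/C[C@@]12C[C@H]3C[C@@H]4C(C)(C)[C@@H](C(C)C)C[C@]4(C1=O)C(=O)[C@@](C(=O)C(C)C)(C2=O)C3(C)C | target

**Step count and risks**

Total: 9 steps. Longest linear sequence: 7 steps (steps 3 to 9 from phloroglucinol; equally steps 1, 2 and 5 to 9 from lavandulol).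

The three steps most likely to fail:

Step 8 (cationic ring closure). The wanted closure must pass a boat-like transition state and competes with protonation of the trisubstituted alkenes (geranyl and prenyl cations can also close onto the acyl-bearing carbon) and with elimination. Fallback: make the cation site-specific with a pre-installed leaving group. Starting from 12, hydrochlorinate only the 1,1-disubstituted alkene in the Markovnikov sense by hydrogen-atom transfer (Co(BF4)2·6H2O with a salen-type ligand, PhSiH3, TsCl, EtOH) to give the tertiary chloride of 12 (isopropenyl converted into 2-chloropropan-2-yl) F4. Solvolyse this in HCO2H buffered with HCO2Na at 0 °C, where ionisation of the tertiary chloride is much faster than alkene protonation, so that only cation 13 forms. This rejoins the route at 14.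

Step 6 (face selectivity of the dearomative geranylation). The catalyst may not control the face, giving both C-6 epimers; the wrong one leads to the 7-exo bicycle, which cannot cage. Fallback: use ring control instead of catalyst control. Starting from 8, close the isopropenyl group onto the phenol ortho to the ketone (CF3CO2H, CH2Cl2; the regioisomeric pyran is separated) to give (3R)-6-chloro-5,7-dihydroxy-8-isobutyryl-2,2-dimethyl-3-prenylchromane F1. C-Geranylate its sodium salt (NaH, toluene, 9); the half-chair pyran forces attack at C-4a anti to the C-3 prenylmethyl group and gives the dearomatised 4a-geranyl chromenone F2. Prenylate (NaOMe, MeOH, 11) to the chloro prenyl diketone F3. Formic acid then ionises the tertiary vinylogous ester of F3 to the same cation as 13, rejoining the route at 14.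

Step 9 (radical cascade). Radical 15 may be reduced before the strained 7-exo closure, or the ring-fusion CH may form as the other epimer (this selectivity is the least predictable in the route). Fallback: run the cascade oxidatively from the enol. Starting from 14, remove chlorine (Zn, AcOH) to give the enolised (1S,5R,7R)-5-geranyl-4-hydroxy-1-isobutyryl-8,8-dimethyl-3,7-diprenylbicyclo[3.3.1]non-3-ene-2,9-dione F5. Oxidise with Mn(OAc)3·2H2O and Cu(OAc)2·H2O in AcOH; the manganese enolate radical cyclises in the same 7-exo/5-exo order and copper ends the cascade by elimination, giving the isopropenyl analogue of the target F6. Hydrogenate only the 1,1-disubstituted alkene (RhCl(PPh3)3, H2, benzene) to rejoin the route at 18.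

**Further compounds**

F1 | step 6 | (3R)-6-chloro-5,7-dihydroxy-8-isobutyryl-2,2-dimethyl-3-prenylchromane | CC(C)C(=O)c1c(O)c(Cl)c(O)c2C[C@@H](CC=C(C)C)C(C)(C)Oc12
F2 | step 6 | dearomatised 4a-geranyl chromenone (pyran retained, chloro-enol) | CC(C)C(=O)C1=C2OC(C)(C)[C@H](CC=C(C)C)C[C@]2(C/C=C(\C)CCC=C(C)C)C(O)=C(Cl)C1=O
F3 | step 6 | chloro prenyl diketone of the 4a-geranyl chromenone (C-Cl epimers) | CC(C)C(=O)C1=C2OC(C)(C)[C@H](CC=C(C)C)C[C@]2(C/C=C(\C)CCC=C(C)C)C(=O)C(Cl)(CC=C(C)C)C1=O
F4 | step 8 | tertiary chloride of 12 (isopropenyl converted into 2-chloropropan-2-yl) | CC(C)C(=O)C1=C(O)C(Cl)(CC=C(C)C)C(=O)[C@@](C/C=C(\C)CCC=C(C)C)(C[C@H](C(C)(C)Cl)CC=C(C)C)C1=O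
F5 | step 9 | (1S,5R,7R)-5-geranyl-4-hydroxy-1-isobutyryl-8,8-dimethyl-3,7-diprenylbicyclo[3.3.1]non-3-ene-2,9-dione | CC(C)=CCC/C(C)=C/C[C@]12C[C@@H](CC=C(C)C)C(C)(C)[C@](C(=O)C(C)C)(C1=O)C(O)=C(CC=C(C)C)C2=O
F6 | step 9 | isopropenyl analogue of the target | CC(C)=CCC/C(C)=C/C[C@@]12C[C@H]3C[C@@H]4C(C)(C)[C@@H](C(C)=C)C[C@]4(C1=O)C(=O)[C@@](C(=O)C(C)C)(C2=O)C3(C)C
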